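The choice here is how to bring substrate and first nucleophile together, by a slow feed or nearly at once, and the earlier runs can show how long the substrate lasts against such a feed.

| flask | substrate | first nucleophile | second nucleophile | temperature | remark | time |
|---|---|---|---|---|---|---|
| midnight | 0.40 M | 0.38 M | 1.6 M | −25 °C | run made earlier |  |
| winter | 0.56 M | 0.38 M | 1.6 M | −14 °C | run made earlier |  |
| autumn | 0.88 M | 0.38 M | 1.6 M | −25 °C | run made earlier |  |
| Tuesday's | 0.40 M | 0.380 M (fed, over 1.5 min) | 1.60 M |  | the addition at −40 °C, then warmed to −20 °C; the feed brings no volume worth counting | 2.5 min |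
| Sunday's | 0.40 M (fed, over 1.5 min) | 0.380 M | 1.60 M | −20 °C | all else is in the flask from the start; the feed brings no volume worth counting | 2.5 min |
| Monday's | 0.40 M (fed, over 10 s) | 0.380 M | 1.60 M | −20 °C | all else is in the flask from the start; the feed brings no volume worth counting | 2.5 min |
| Saturday's | 0.40 M | 0.380 M (fed, over 1.5 min) | 1.60 M | −20 °C | all else is in the flask from the start; the feed brings no volume worth counting | 2.5 min |

midnight run (percent of the substrate charged)

| time / s | target / % |
|---|---|
| 10.0 | 3.5 |
| 20.0 | 5.5 |
| 30.0 | 7.7 |
| 50.0 | 12.1 |
| 60.0 | 13.9 |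
| 90.0 | 18.3 |

winter run (percent of the substrate charged)

| time / min | target / % |
|---|---|
| 0.500 | 17.5 |
| 1.00 | 22.4 |
| 1.50 | 22.5 |
| 2.00 | 23.0 |
| 2.50 | 22.8 |
| 3.00 | 22.2 |

autumn run (percent of the substrate charged)

| time / min | target / % |
|---|---|
| 0.500 | 7.2 |
| 1.00 | 13.7 |
| 1.50 | 16.9 |
| 2.00 | 19.6 |
| 2.50 | 20.7 |
| 3.00 | 22.1 |

(each reading ± 0.3 percentage points)



- the flask with the highest amount of target, in percent of the substrate charged ("all alike" if they lie within 1.5 percentage points) (Tuesday's / Sunday's / Monday's / Saturday's / all alike)
- final target, as a percentage of the substrate charged, in Tuesday's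
- final target, as a percentage of the substrate charged, in Sunday's
- final target, as a percentage of the substrate charged, in Monday's
- final target, as a percentage of the substrate charged, in Saturday's

The winter run reads flat near 23.0 % from 1.00 min on, with 33.9 % of the first nucleophile taken up into target, so either the substrate or the first nucleophile has stopped being available. The earlier runs share one charge of first nucleophile, so this is a choice of reckoning and not a finding. This reckoning takes the first of the two: substrate leaves at its own first-order rate, whatever is present.

Two runs at −25 °C then measure that rate from the shape of the target curve. Equal time steps in the midnight run give 0.686 min⁻¹, while the autumn run gives 0.786 min⁻¹, which is higher. Autumn is the one that cheats, since by its last reading target has taken up half of the first nucleophile, against 19.3 % at midnight, and so its curve bends for a second reason.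

Keeping the midnight value, the winter run gives 2.86 min⁻¹. Interpolating the logarithm in temperature gives 1.31 min⁻¹ at −20 °C. Its inverse, 0.762 min, is the substrate lifetime, the mean time a substrate molecule lasts in the flask.

A feed of 1.5 min is 1.97 lifetimes. Integrating the first-order loss against a linear feed, substrate in Saturday's meets on average 43.7 % of the first nucleophile charge. Taking target in proportion to that share, with the winter reading of 23.0 % standing for a full charge although it was taken at −14 °C, gives an estimate of about 10.1 % of target. In Sunday's, where the substrate is the one fed, the loss integrated over that feed leaves 11.8 % of the substrate unturned at 2.5 min, which on the same footing gives about 20.3 %.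

The forecast names Monday's, with 21 % in Tuesday's, 19 % in Sunday's, 28 % in Monday's and 26 % in Saturday's, on the ground that “A is wasted in a first-order side loss”, where A is the first nucleophile. The two part on Saturday's, where this reckoning stands lower than the forecast.

The flasks give 25.3 % in Monday's, 23.3 % in Sunday's, 19.2 % in Tuesday's and 13.4 % in Saturday's.

target ⇌ isomer of the product (K = 1.10, k = 3.00 × 10⁻⁴ s⁻¹, Ea = 78.0 kJ mol⁻¹, ΔH = −44.0 kJ mol⁻¹); second nucleophile ⇌ dormant form (K = 0.170, k = 0.0550 s⁻¹, Ea = 64.0 kJ mol⁻¹, ΔH = −75.0 kJ mol⁻¹); first nucleophile → decomposition product (k = 3.00 × 10⁻⁶ s⁻¹, Ea = 81.0 kJ mol⁻¹); substrate → intermediate (k = 0.0190 s⁻¹, Ea = 64.0 kJ mol⁻¹); intermediate → solvolysis product (k = 5.70 s⁻¹, Ea = 61.0 kJ mol⁻¹); first nucleophile + intermediate → target (k = 15.0 M⁻¹ s⁻¹, Ea = 43.0 kJ mol⁻¹); second nucleophile + intermediate → other capture product (k = 5.30 M⁻¹ s⁻¹, Ea = 37.0 kJ mol⁻¹); (constants at −20 °C) In Saturday's, the conversion of substrate into intermediate has half its turnover up to 2.5 min behind it at 0.559 min, against a half-life of 0.528 min from the substrate lifetime, and this is shorter than the feed of 1.5 min, so 37.3 % of the first nucleophile has entered by then. In Sunday's, the reckoned 11.8 % of substrate stands against 15.3 % in the flask at 2.50 min.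

Readings and results stem from a simulated flask with made-up constants; noise was put on by code.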